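| flask | electrophile | nucleophile | time |
|---|---|---|---|
| ash | 45 mM | 45.0 mM | 5.0 min |
| maple | 45 mM | 58.0 mM | 5.0 min |

    electrophile + nucleophile ⇌ acid set free + target (K1 = 0.52, k1 = 0.078 M⁻¹ s⁻¹)
    nucleophile + acid set free ⇌ protonated nucleophile, settled at all times (K2 = 1800 M⁻¹)
    electrophile + target → side product (k3 = 0.0052 M⁻¹ s⁻¹)
    target → over-reaction product (k4 = 0.0051 s⁻¹)

* part of the electrophile that has reacted at the end, ash
* part of the electrophile that has reacted at the end, maple
* what raising the concentration of nucleophile from its lowest to its highest value here does to the part of the electrophile that has reacted (changes below 5 percentage points count as none) (it rises / no change / it falls)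

- percentages count the electrophile that a species holds: one side product counts as two
- run time (ash): 5.0 min

Slowness comes first. The forward constant times the charged nucleophile gives 0.211 min⁻¹, the clock rate of ash, a pseudo-first-order constant for a first pass. Counted forward, with c(nucleophile) held at its charge, electrophile in ash has a half-life of 3.29 min, shorter than the run. So the first answer for ash is 65.1% reacted.

But the second step has K times the charged c(nucleophile) of ash equal to 81.0, so acid set free goes onto nucleophile. In this reckoning each electrophile reacted costs two nucleophiles. The first answer would then cost 58.6 mM, more than the 45.0 mM charged.

So that answer goes back in. If x of electrophile has reacted, c(electrophile) has fallen by x and c(nucleophile) by 2x. The way back and the side paths stay out of this count. With equal charges, as in ash, the reacted part X then obeys (1 − X)/(1 − 2X) = exp(clock rate × time). This gives 39.4% for ash. The same integration with unequal charges gives 48.9% for maple. The rise of 9.5 percentage points exceeds the margin.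

The forecast gives 40% for ash and 49.4% for maple, and says it rises, holding that “each electrophile effectively costs two nucleophiles”. Its ash figure stands a little above this reckoning, and so does its maple figure.

Ash reaches 40.3% reacted and maple 49.7%. As for that part, when nucleophile is raised from ash to maple, it rises, a change of 9.4 points. Ash ends with nucleophile at 23% of its charge, less than electrophile at 60% of its own, which reads as 1.91 nucleophiles lost per electrophile reacted. The clock rate of ash, put into the same rule for a reading at 3.0 min, gives 31.9%, and ash at that time stands at 32.4%.

(The numbers stand for no real mixture; what happens was integrated by code.)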